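| flask | Z | E | remark | time |
|---|---|---|---|---|
| red | 10 mM | 2 equiv | run made earlier |  |
| teal | 15 mM | 2 equiv | run made earlier |  |
| grey | 20 mM | 1 equiv | run made earlier |  |
| flask | 20 mM | 2.00 equiv |  | 3.0 h |

| run | time / h | L / % | X / % |
|---|---|---|---|
| red | 0.250 | 69.5 | 31.0 |
| red | 0.500 | 69.0 | 31.5 |
| red | 0.833 | 69.1 | 31.0 |
| red | 1.33 | 69.2 | 30.5 |
| red | 2.00 | 69.7 | 30.9 |
| red | 4.00 | 68.7 | 31.2 |
| teal | 0.250 | 59.8 | 40.1 |
| teal | 0.667 | 59.4 | 40.3 |
| teal | 1.33 | 59.6 | 40.3 |
| teal | 2.00 | 60.2 | 40.3 |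
| teal | 3.00 | 59.6 | 40.4 |
| teal | 4.00 | 59.3 | 40.4 |
| grey | 0.333 | 77.8 | 22.2 |
| grey | 0.833 | 77.9 | 22.5 |
| grey | 1.50 | 77.0 | 22.6 |
| grey | 2.50 | 77.6 | 22.1 |
| grey | 4.00 | 77.5 | 22.3 |

(readings scatter by 0.3 percentage points)

- share of L in L plus X at 3.0 s
- share of L in L plus X at 3.0 h

- The red run stopped changing before its first reading at 0.250 h, yet the teal and grey runs ended at other shares, so I asked where each Z goes rather than when.
- I followed one Z: it can meet E and become X, or turn by itself into D, which E turns into L. The odds of L against X are then K/E, with K a fixed concentration (kinetic control).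
- Counting one E lost per Z and leaving the step from E to Q aside, I took mean E over a run as its charge minus half of the Z charged.
- Red's last reading gave L/X = 2.20 at mean E 15.0 mM, so K = 33.0 mM.
- For the flask, mean E is 30.0 mM, so K over mean E is 1.10. This is the fork number F, the odds of L against X for one Z at mean E; the chance of L is F over one plus F.
- Was one number enough? Teal: 59.5% reckoned, 59.5% read. Grey missed by 0.9 percentage points, with readings scattering by 0.3 points.
- I committed to 52.4% for the flask at 3.0 h. For 3.0 s, E at its charge gives 45.2%, and I expected less: L comes by way of D, X directly.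
- The forecast gave 46% and 52.8%, noting that “every run had finished by the first reading”, and its late share stood slightly above mine.
- The flask gave 37.2% at 3.0 s, below my 45.2%, and 52.5% at 3.0 h, beside my 52.4% from F = 1.10.

    Z ⇌ D (K = 1.85, k = 0.0205 s⁻¹)
    Z + E → X (k = 0.757 M⁻¹ s⁻¹)
    E + D → L (k = 52.3 M⁻¹ s⁻¹)
    E ⇌ Q (K = 0.466, k = 0.0134 s⁻¹)

- At the start of the flask, Z left by the forward step to D at 0.68 of its rate by the step with E to X; F weighs the same two ways out of Z, but at mean E and with K read from the red run. The neighbour with 12 mM of Z, at the same equivalents, has F = 1.83, which reckons 64.7%, and it gave 64.9%.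

The runs are calculated for substances that don't exist, noise included.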